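**Plan**

1. Last cut: the two O–CH3 bonds on the A ring, on either side of its single formyl group.
2. Main cut: O1–C2 and C4–C4a of the chroman (A ring fused, B ring on C2). This gives 4-hydroxy-2,6-dimethoxybenzaldehyde and a C2–C3–C4 unit bound to the diformylphloroglucinol ring as a vinylogous o-quinone methide, stored as its racemic 2H-chromene.
3. The chromene is cut at its aryl–CH and O–CH(isobutyl) bonds into 2,4-diformylphloroglucinol (from phloroglucinol) and 2-isopropyl-5-methylhex-2-enal.
4. Enabling feature: C2–C3–C4 with its isopropyl and isobutyl groups is the aldol dimer of isovaleraldehyde, held between two phloroglucinol rings (on C2 and C4) and bridged by O1. One ring can therefore carry the chain as a 1,3-dielectrophile while the other delivers carbon, then oxygen.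
5. Forward order: formylation, a sacrificial pyran (chromene) ring, its opening and closure of the final pyran ring onto the second arene, then demethylation.
6. Stereochemistry: all three centres arise in the annulation. C4 comes from the chiral phosphoric acid, C3 from protonation under allylic strain (3,4-cis), C2 from reversible closure (2,3-trans); the chromene's own centre is erased.

Key step: step 3

Assumption: the sense of induction of the phosphoric acid cannot be predicted for this new annulation; TRIP, the BINOL hydrogen phosphate with 2,4,6-triisopropylphenyl groups at C3 and C3′, is used as the enantiomer that gives 4S, with the sense at C4 checked in the first run.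

**Step 1**
Reactants: 1 phloroglucinol (benzene-1,3,5-triol)
Product: 3 2,4,6-trihydroxybenzene-1,3-dicarbaldehyde (2,4-diformylphloroglucinol), via bis-iminium salt 2 (not isolated)
Conditions: POCl3 (2.2 equiv), DMF (2.2 equiv), 1,4-dioxane, 0 °C → rt; then H2O
Reagents that add atoms: N,N-dimethylformamide, CN(C)C=O; water, O
Why: Vilsmeier–Haack formylation: the chloroiminium ion formed from DMF and POCl3 substitutes two of the three equivalent, doubly activated ring carbons of 1, each iminium group deactivating the ring enough that about two equivalents of reagent should stop at bis-iminium salt 2, which water hydrolyses to the dialdehyde.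

**Step 2**
Reactants: 3 2,4-diformylphloroglucinol; 4 (E)-2-isopropyl-5-methylhex-2-enal
Product: 6 rac-5,7-dihydroxy-2-(2-methylpropyl)-3-(propan-2-yl)-2H-chromene-6,8-dicarbaldehyde, via allylic carbinol 5 (not isolated)
Conditions: piperidine (20 mol %), AcOH (20 mol %), toluene–THF, 80 °C
Reagents that add atoms: none
Why: Amine-catalysed Knoevenagel condensation followed by oxa-6π electrocyclisation (the formal [3+3] chromene synthesis from phenols and enals): the single free ring carbon of 3 adds to the carbonyl carbon of 4, activated as its iminium ion, to give carbinol 5 or its amine-bound equivalent, loss of water then gives the vinylogous o-quinone methide with isobutyl outward (this is compound 7, which step 3 regenerates from 6), and either of the two equivalent flanking phenol oxygens closes the 2H-pyran, the new C2 centre arising racemic, which is acceptable because step 3 erases it; a secondary amine salt is chosen because a primary amine would be held by the formyl groups as an enaminone.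

**Step 3**
Reactants: 6 rac-5,7-dihydroxy-2-(2-methylpropyl)-3-(propan-2-yl)-2H-chromene-6,8-dicarbaldehyde; 8 4-hydroxy-2,6-dimethoxybenzaldehyde
Product: 11 (2R,3R,4S)-2-(3,5-diformyl-2,4,6-trihydroxyphenyl)-5,7-dimethoxy-4-(2-methylpropyl)-3-(propan-2-yl)-3,4-dihydro-2H-chromene-6-carbaldehyde (2,3-trans-3,4-cis), via vinyl quinone methide 7 (not isolated), via styrene 9 (not isolated), via quinone methide 10 (not isolated)
Conditions: 8 (1.5 equiv), TRIP (10 mol %; enantiomer chosen for the (4S)-chroman), 4 Å MS, PhCF3, 0 °C → rt, then 50 °C
Reagents that add atoms: none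
Why: Proposed new method: the phosphoric acid assists opening of the O–C2 bond of 6 (retro-oxa-6π) to the planar vinylogous o-quinone methide 7, so both enantiomers of 6 converge on one achiral electrophile; hydrogen-bonded to the quinone methide carbonyl and to the hydroxyl of 8, it holds 7 in the cisoid form in which the isobutyl-bearing δ-carbon lies near that carbonyl and guides the ortho carbon of 8 onto it (1,6-addition, C4–C4a) to give (Z)-styrene 9, which is protonated at C3 to o-quinone methide 10 and closed by the A-ring oxygen (O1–C2). The closest known reactions are chiral phosphoric acid-catalysed Friedel–Crafts additions and formal cycloadditions of phenols and naphthols with o-quinone methides generated in situ, and the reversible opening of 2H-chromenes to vinyl o-quinone methides. The pyran ring closes by 6-exo-trig oxa-conjugate addition of the phenol oxygen to the methide carbon of 10. C4 (S) is set by the catalyst, which shields one face of the δ-carbon in the hydrogen-bonded assembly; C3 (R) follows from protonation of 9 anti to the new aryl group on the conformer whose C4–H bond eclipses the alkene (allylic 1,3-strain with the cis B ring), which places isopropyl cis to isobutyl and is backed by the stability of the half-chair with 3-isopropyl equatorial and 4-isobutyl pseudoaxial away from the peri 5-methoxy group, since 9, 10 and 11 interconvert under the acid; C2 (R) is set by reversible closure to the 2,3-trans isomer with the aryl group equatorial. The step needs 1,6- over 1,4-addition and C- over O-alkylation: the benzylic terminus of 7 is screened by the two ortho oxygens of its ring and by the isopropyl group, O-adducts are ethers of a stabilised cation and revert, and only the 1,6-C-adduct can drain into the chroman. The A-ring regiochemistry is fixed because 8 has two equivalent ortho carbons and one free hydroxyl, and 7 cannot self-condense because its ring has no free carbon.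

**Step 4**
Reactants: 11 (2R,3R,4S)-2-(3,5-diformyl-2,4,6-trihydroxyphenyl)-5,7-dimethoxy-4-(2-methylpropyl)-3-(propan-2-yl)-3,4-dihydro-2H-chromene-6-carbaldehyde
Product: 12 (2R,3R,4S)-2-(3,5-diformyl-2,4,6-trihydroxyphenyl)-5,7-dihydroxy-4-(2-methylpropyl)-3-(propan-2-yl)-3,4-dihydro-2H-chromene-6-carbaldehyde (CNP0328914.1)
Conditions: BCl3 (excess), n-Bu4NI, CH2Cl2, −78 → 0 °C; then H2O
Reagents that add atoms: none
Why: Lewis acid-mediated O-demethylation: boron binds the formyl oxygen and each flanking methoxy oxygen in turn and iodide removes the methyl groups by SN2 at low temperature, conditions under which aryl aldehydes and the chroman are retained, and no stereocentre is touched because a transient opening of O1–C2 could only reclose to the same favoured 2,3-trans arrangement.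

**Compound list**

1 | phloroglucinol (benzene-1,3,5-triol) | Oc1cc(O)cc(O)c1 | starting material
2 | (2,4,6-trihydroxy-1,3-phenylene)bis(N,N-dimethylmethaniminium) dichloride (bis-iminium salt) | C[N+](C)=Cc1c(O)cc(O)c(C=[N+](C)C)c1O.[Cl-].[Cl-] | intermediate (not isolated)
3 | 2,4,6-trihydroxybenzene-1,3-dicarbaldehyde (2,4-diformylphloroglucinol) | O=Cc1c(O)cc(O)c(C=O)c1O | intermediate
4 | (E)-2-isopropyl-5-methylhex-2-enal | CC(C)C/C=C(/C=O)C(C)C | starting material
5 | rac-2,4,6-trihydroxy-5-[(2E)-1-hydroxy-5-methyl-2-(propan-2-yl)hex-2-en-1-yl]benzene-1,3-dicarbaldehyde (allylic carbinol, Knoevenagel aldol adduct) | CC(C)C/C=C(/C(O)c1c(O)c(C=O)c(O)c(C=O)c1O)C(C)C | intermediate (not isolated)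
6 | rac-5,7-dihydroxy-2-(2-methylpropyl)-3-(propan-2-yl)-2H-chromene-6,8-dicarbaldehyde | CC(C)CC1Oc2c(C=O)c(O)c(C=O)c(O)c2C=C1C(C)C | intermediate
7 | 2,4-diformyl-3,5-dihydroxy-6-[(2E)-5-methyl-2-(propan-2-yl)hex-2-en-1-ylidene]cyclohexa-2,4-dien-1-one (vinylogous o-quinone methide; exocyclic geometry undefined) | CC(C)C/C=C(/C=C1C(=O)C(C=O)=C(O)C(C=O)=C1O)C(C)C | intermediate (not isolated)
8 | 4-hydroxy-2,6-dimethoxybenzaldehyde | COc1cc(O)cc(OC)c1C=O | starting material
9 | 5-[(1Z,3S)-3-(3-formyl-6-hydroxy-2,4-dimethoxyphenyl)-5-methyl-2-(propan-2-yl)hex-1-en-1-yl]-2,4,6-trihydroxybenzene-1,3-dicarbaldehyde (1,6-adduct, o-hydroxystyrene) | CC(C)C[C@H](c1c(O)cc(OC)c(C=O)c1OC)/C(C(C)C)=C\c1c(O)c(C=O)c(O)c(C=O)c1O | intermediate (not isolated)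
10 | 2,4-diformyl-6-[(2S,3S)-3-(3-formyl-6-hydroxy-2,4-dimethoxyphenyl)-5-methyl-2-(propan-2-yl)hexylidene]-3,5-dihydroxycyclohexa-2,4-dien-1-one (second o-quinone methide) | CC(C)C[C@H](c1c(O)cc(OC)c(C=O)c1OC)[C@@H](C(C)C)C=C1C(=O)C(C=O)=C(O)C(C=O)=C1O | intermediate (not isolated)
11 | (2R,3R,4S)-2-(3,5-diformyl-2,4,6-trihydroxyphenyl)-5,7-dimethoxy-4-(2-methylpropyl)-3-(propan-2-yl)-3,4-dihydro-2H-chromene-6-carbaldehyde | CC(C)C[C@@H]1c2c(cc(OC)c(C=O)c2OC)O[C@@H](c2c(O)c(C=O)c(O)c(C=O)c2O)[C@@H]1C(C)C | intermediate
12 | (2R,3R,4S)-2-(3,5-diformyl-2,4,6-trihydroxyphenyl)-5,7-dihydroxy-4-(2-methylpropyl)-3-(propan-2-yl)-3,4-dihydro-2H-chromene-6-carbaldehyde | CC(C)C[C@@H]1c2c(cc(O)c(C=O)c2O)O[C@@H](c2c(O)c(C=O)c(O)c(C=O)c2O)[C@@H]1C(C)C | target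

**Step count**

Total steps: 4. Longest linear sequence: 4 steps (1 → 3 → 6 → 11 → 12).

**Steps most likely to fail**

Step 3 (new method). The electron-poor phenol may add too slowly, so that the vinyl quinone methide drains by 1,7-hydrogen shift to a dienylphenol. Addition may also occur at the benzylic terminus or through oxygen, or with poor facial control at C4. The fallback uses the established inverse-demand oxa-Diels–Alder reaction of an o-quinone methide with an o-hydroxystyrene; it sets out from 3 and 8 and returns at 11. Dialdehyde 3, isovaleraldehyde F1 (purchased) and phenylboronic acid (cat. EtCO2H, toluene, Dean–Stark) should give benzodioxaborin F2 by Nagata ortho-hydroxyalkylation. Heating F2 releases o-quinone methide F3, whose 1,5-hydrogen shift gives (E)-styrene F4. Phenol 8 and F1 are then condensed (piperidinium acetate, toluene, heat) in the presence of F4. The Knoevenagel-derived o-quinone methide F5 should add to F4 with its oxygen at the benzylic carbon, the E-alkene fixing 2,3-trans. The 3,4-cis diastereomer would be separated by chromatography and resolved by preparative HPLC on a chiral stationary phase, giving 11 and leaving its enantiomer F6.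

Step 2. The Knoevenagel condensation of the α-branched enal with the deactivated, hydrogen-bonded phenol may be sluggish, conjugate addition at the β-carbon may compete with attack at the carbonyl carbon, and prolonged heating may divert the quinone methide. The fallback reverses the order of events; it sets out from 1 and 4 and returns at 6. Phloroglucinol 1 (in excess, to suppress double annulation) is condensed with 4 under EDDA to chromenediol F7. The two remaining, strongly activated ring positions are then formylated under Vilsmeier–Haack conditions through bis-iminium salt F8, whose hydrolysis gives 6.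

Step 4. Cleavage may stop after the first methyl ether because the second lies on the far side of an already chelated formyl group, and forcing conditions may open O1–C2 and erode C3. The fallback changes the protecting group; it sets out from 6 and returns at 12. Vilsmeier–Haack formylation of 3,5-bis(benzyloxy)phenol F9 (purchased) para to the hydroxyl, through iminium salt F10, should give 2,6-bis(benzyloxy)-4-hydroxybenzaldehyde F11. This replaces 8 in the annulation with 6 under the conditions of step 3, giving dibenzyl ether F12. BCl3 with pentamethylbenzene in CH2Cl2 at −78 °C then removes both benzyl groups to give 12.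

**Further compounds**

F1 | step 3 | 3-methylbutanal (isovaleraldehyde, purchased) | CC(C)CC=O
F2 | step 3 | rac-5,7-dihydroxy-4-(2-methylpropyl)-2-phenyl-4H-1,3,2-benzodioxaborinine-6,8-dicarbaldehyde | CC(C)CC1OB(c2ccccc2)Oc2c(C=O)c(O)c(C=O)c(O)c12
F3 | step 3 | 2,4-diformyl-3,5-dihydroxy-6-(3-methylbutylidene)cyclohexa-2,4-dien-1-one | CC(C)CC=C1C(=O)C(C=O)=C(O)C(C=O)=C1O
F4 | step 3 | 2,4,6-trihydroxy-5-[(1E)-3-methylbut-1-en-1-yl]benzene-1,3-dicarbaldehyde | CC(C)/C=C/c1c(O)c(C=O)c(O)c(C=O)c1O
F5 | step 3 | 4-formyl-3,5-dimethoxy-6-(3-methylbutylidene)cyclohexa-2,4-dien-1-one | CC(C)CC=C1C(=O)C=C(OC)C(C=O)=C1OC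
F6 | step 3 | (2S,3S,4R)-2-(3,5-diformyl-2,4,6-trihydroxyphenyl)-5,7-dimethoxy-4-(2-methylpropyl)-3-(propan-2-yl)-3,4-dihydro-2H-chromene-6-carbaldehyde (enantiomer of 11) | CC(C)C[C@H]1c2c(cc(OC)c(C=O)c2OC)O[C@H](c2c(O)c(C=O)c(O)c(C=O)c2O)[C@H]1C(C)C
F7 | step 2 | rac-2-(2-methylpropyl)-3-(propan-2-yl)-2H-chromene-5,7-diol | CC(C)CC1Oc2cc(O)cc(O)c2C=C1C(C)C
F8 | step 2 | rac-[5,7-dihydroxy-2-(2-methylpropyl)-3-(propan-2-yl)-2H-chromene-6,8-diyl]bis(N,N-dimethylmethaniminium) dichloride | CC(C)CC1Oc2c(C=[N+](C)C)c(O)c(C=[N+](C)C)c(O)c2C=C1C(C)C.[Cl-].[Cl-]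
F9 | step 4 | 3,5-bis(benzyloxy)phenol (purchased) | Oc1cc(OCc2ccccc2)cc(OCc2ccccc2)c1
F10 | step 4 | [2,6-bis(benzyloxy)-4-hydroxyphenyl]-N,N-dimethylmethaniminium chloride | C[N+](C)=Cc1c(OCc2ccccc2)cc(O)cc1OCc1ccccc1.[Cl-]
F11 | step 4 | 2,6-bis(benzyloxy)-4-hydroxybenzaldehyde | O=Cc1c(OCc2ccccc2)cc(O)cc1OCc1ccccc1
F12 | step 4 | (2R,3R,4S)-5,7-bis(benzyloxy)-2-(3,5-diformyl-2,4,6-trihydroxyphenyl)-4-(2-methylpropyl)-3-(propan-2-yl)-3,4-dihydro-2H-chromene-6-carbaldehyde | CC(C)C[C@@H]1c2c(cc(OCc3ccccc3)c(C=O)c2OCc2ccccc2)O[C@@H](c2c(O)c(C=O)c(O)c(C=O)c2O)[C@@H]1C(C)C
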